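# Target: synthesis design

## The problem

The target is a bridged bicycle. A cyclohexene (C8, C9, C10, C11, C14, C15) is spanned across its 1,4-related allylic carbons C8 and C11 by the chain C12–C13–C2(CH3)=C3–C4(OH)–C5–C6(CH3)(C19H2OH)–O7, which closes a twelve-membered oxacycle; a butenolide (C16 carbonyl on C15, C18 methylene on C14) is fused to the ring alkene. It has five stereocentres (4S, 6S, 8R, 10R, 11S) and a (2Z) trisubstituted alkene. The methyls on C10 and on the quaternary C11 are cis, and O7 on C8 lies on the opposite ring face, the same face as C12, as the bridge demands. C10 and C11 must be set together; they can bias C8, but hydride addition under substrate control is expected to put the C8 oxygen cis to the C10 methyl, so C8 needs reagent control. C4 and C6 sit in the bridge, too far from the ring in any open-chain precursor to be controlled by it, so each needs its own source of chirality, and the Z geometry must be fixed before the ring is closed. The hardest single bond is the ether between the secondary C8 and the fully substituted C6. The fragile parts are the γ-alkoxybutenolide (base can open the lactone or expel O7 through the C18 dienolate), the allylic C4 carbinol and the tertiary ether toward strong acid. The feature that opens the route is the cyclohexene itself: adjacent cis methyls on C10 and C11, oxygen on C8 para to C11, and a one-carbon oxygenated branch (C18) on C14 are the pattern left by (E)-2-methylbut-2-enal adding to a 2-silyloxy-1,3-diene that carries CH2O at its terminus.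

## Retrosynthesis

**Last step.** Target 32 is taken back to its C4 silyl ether 31. Only one protecting group remains at the end, and it is removed with buffered HF because basic fluoride would endanger the γ-alkoxybutenolide.

**Macrocycle.** In 31 the C13–C2 bond is cut, giving the open-chain ether 29 with a vinyl group on C11 and a (Z)-vinyl iodide at C2. The forward reaction is hydroboration to alkylborane 30 and an intramolecular B-alkyl Suzuki–Miyaura coupling.
- Closing the ring at the ether instead would combine the hardest bond and the entropic cost in one event, at a dilution where the hydroxyl must outrun unimolecular rearrangement of the epoxide.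
- Closing at C3–C4 or by metathesis at C2=C3 would leave C4 or the alkene geometry uncontrolled.
- The Suzuki closure carries the Z geometry in from the iodide, and 29 has no large ring.
- It asks for selective hydroboration of the one monosubstituted alkene and for a base mild enough for the butenolide.

**Tertiary ether.** In 29 the C6–O7 bond is cut, giving alcohol 12 and the 2,2-disubstituted epoxide 28. Forward, a Lewis acid opens the epoxide at its tertiary carbon with inversion, so (R)-28 gives the (6S) ether and the epoxide oxygen becomes the C19 hydroxyl. The other cut, C8–O7, would need a tertiary alkoxide to displace at a hindered secondary carbon next to an electron-poor alkene. The step needs a high concentration of 12 and a low temperature.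

**Butenolide and C8.** Alcohol 12 comes from iodo diol 11 by carbonylative lactonisation, which brings in C16 as CO. Diol 11 is the desilylated form of 10, whose C8 carbinol is set by a reagent-controlled reduction of iodoenone 9. Iodoenone 9 comes from enone 8 by α-iodination, 8 from silyl enol ether 7 by Saegusa–Ito oxidation, and 7 from aldehyde 6 by methylenation. Each operation uses the functionality the cycloaddition leaves behind: the enol ether places the enone, and the formyl group becomes C12=C13.

**Key disconnection.** Adduct 6 is cut at C9–C10 and C11–C14 into diene 4 and (E)-2-methylbut-2-enal 5. One catalytic step builds the ring, the quaternary C11 and the cis methyl pair, and leaves C8 and C18 oxygenated. Stepwise alkylation of a preformed ring would have to set the quaternary centre against a neighbouring methyl.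

**Diene.** Diene 4 comes from enone 3 by silyl enol ether formation, and 3 from aldehyde 1 and ylide 2 by a Wittig reaction.

**Side-chain fragment.** Epoxide 28 is closed from diol 26 through monotosylate 27. Diol 26 comes from acetonide 25, the silyl ether of (Z)-iodo alcohol 24. Alcohol 24 arises from propargylic alcohol 22 by trans-hydroalumination (alanate 23) and iodination, which fixes the Z geometry. C4 in 22 is set by catalyst-controlled transfer hydrogenation of ynone 21. Ynone 21 comes from alcohol 20, made from aldehyde 18 and the propynyl Grignard reagent 19. Aldehyde 18 comes from alkene 16 by ozonolysis (ozonide 17), 16 from diol 15, and 15 from (S)-2-methylglycidol 13 and vinyl Grignard reagent 14. C6 is thus bought, and C4 is set by a catalyst; neither depends on the other.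

## Roads not taken

**Alternative 1:** The cut is C5–C6. The forward key step is an Ireland–Claisen ring contraction: the ester of a lactate unit already attached to O7 is enolised and silylated, and the [3,3] shift runs through a vinyl group on C3 to give acid A1.
- Merits: the fully substituted C6 is made by C–C bond formation and the large ring by lactonisation. Both are more dependable than making a tertiary C–O bond, and in this respect the road is better than the chosen one.
- Weak points: the configuration at C6 depends on enolate geometry of an α-alkoxy ester and on chair versus boat topology inside a twelve-membered ring, neither of which is easy to predict. The product carries the wrong oxidation pattern in three places: C2–O instead of C4–O with an (E)-C3=C4 alkene, a C6 acid instead of CH2OH, and a butenolide at the diol level. It therefore needs an allylic transposition that also inverts the alkene geometry, a reduction and a late lactone oxidation.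
- Against it, the chosen plan sets C4 and the Z alkene in final form in a small fragment, has the butenolide carbons in place soon after the cycloaddition, and is convergent.

**Alternative 2:** The cut is C8–C15. The forward key step opens, with TiCl4, an acetal that ties C8 to both oxygens of the C6/C19 diol. Loss of the primary oxygen leaves an oxocarbenium ion at C8, which the enol carbon C15 of a β-keto ester on C11 captures to give bicycle A2.
- Merits: the tertiary ether comes from an acetal, the easiest way to attach a hindered oxygen, and the C19 hydroxyl is released in the same step. On this point it is better than the chosen plan.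
- Weak points: the cyclohexene is formed last, inside a macrocycle, so C10 and the quaternary C11 must be built on an open chain without the help of a cycloaddition. The facial selectivity at C8 rests on transannular preferences that cannot be foreseen, and which acetal C–O bond breaks is not guaranteed. A2 still lacks C18, which has to be added to C14 afterwards.
- Against it, the chosen plan secures C10 and C11 by a catalytic reaction of a well-studied type and introduces C18 with the diene.

**Alternative 3:** The cuts are the C10–methyl and C11–C12 bonds. The forward key step is a three-component coupling on a terpene-derived six-membered enone: Me2CuLi adds to C10 anti to the C8 silyloxy group, and the enolate is allylated at C11 anti to the new methyl, giving ketone A3.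
- Merits: cheap chiral-pool material, no chiral catalyst, and C8 correct from the start, so the late reagent-controlled reduction of the chosen plan is avoided. In these respects it is better.
- Weak points: alkylating a 2,3-disubstituted enolate to a quaternary centre is only moderately selective and competes with enolate equilibration. The allyl group must be reshaped to the two-carbon C12–C13 link, and both butenolide carbons (C16, C18) must still be added around the C14 ketone.
- Against it, the cycloaddition sets the quaternary centre suprafacially from the alkene geometry and delivers C18 and the C8 handle in the same step.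

Key step: step 3

Assumption (sense of induction in step 3): by the usual organisation of a 2-substituted enal on the cationic oxazaborolidine (formyl C–H bound to the ring oxygen, s-trans enal over the aryl group), the (S)-catalyst should expose the face of 5 that is Re at C2 and Si at C3; if the first adduct proves antipodal, the (R)-catalyst is used unchanged.

Assumption (supply): (S)-2-methylglycidol 13 is taken as purchasable in enantiopure form.

## Route

Step 1
Reactants: 1 (tert-butyldimethylsilyloxy)acetaldehyde; 2 1-(triphenylphosphoranylidene)propan-2-one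
Product: 3 (E)-5-(tert-butyldimethylsilyloxy)pent-3-en-2-one
Conditions: CH2Cl2, rt
Reagents that add atoms: none
Why: Wittig olefination with a stabilised ylide, which should give the (E)-enone; the silyl ether is inert.

Step 2
Reactants: 3 (E)-5-(tert-butyldimethylsilyloxy)pent-3-en-2-one
Product: 4 (E)-5-(tert-butyldimethylsilyloxy)-2-(triisopropylsilyloxy)penta-1,3-diene
Conditions: TIPSOTf, Et3N, CH2Cl2, 0 °C
Reagents that add atoms: triisopropylsilyl trifluoromethanesulfonate, CC(C)[Si](C(C)C)(C(C)C)OS(=O)(=O)C(F)(F)F
Why: Soft enolisation of the methyl ketone (silyl triflate and amine) at the methyl group gives the cross-conjugated 2-silyloxydiene; the E alkene is not touched, and the bulky silyl group is chosen to survive the acid of step 3.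

Step 3
Reactants: 4 (E)-5-(tert-butyldimethylsilyloxy)-2-(triisopropylsilyloxy)penta-1,3-diene; 5 (E)-2-methylbut-2-enal
Product: 6 (1S,2R,6R)-2-[(tert-butyldimethylsilyloxy)methyl]-1,6-dimethyl-4-(triisopropylsilyloxy)cyclohex-3-ene-1-carbaldehyde
Conditions: (S)-3,3-diphenyl-1-(2-methylphenyl)tetrahydro-1H,3H-pyrrolo[1,2-c][1,3,2]oxazaborole·HN(SO2CF3)2 (20 mol%), CH2Cl2, −78 to −40 °C
Reagents that add atoms: none
Why: The N-protonated oxazaborolidine binds the formyl oxygen of 5 anti to the alkene and lowers its LUMO; a concerted but asynchronous [4+2] addition follows in which C9 of 4 bonds to the β-carbon C10 ahead of C14 bonding to the α-carbon C11. The closest known reaction type is the cationic-oxazaborolidine-catalysed enantioselective Diels–Alder reaction of 2-substituted and 2,3-disubstituted enals with 2-(triisopropylsilyloxy)dienes. The six-membered carbocycle closes by intermolecular cycloaddition, suprafacial on both partners. Suprafacial addition turns the E geometry of 5 into the cis relation of the C10 and C11 methyls. The absolute configuration (10R,11S) comes from the catalyst, whose aryl group covers one face of the bound enal so that the diene adds to the C2-Re/C3-Si face. C14 is expected to form with the formyl group endo (cis to the silyloxymethyl group), but this centre becomes sp2 in step 5, so either C14 epimer serves. Regiochemistry needs the 2-silyloxy group, which makes C9 the nucleophilic terminus, and is reinforced by the terminal substituent, so that oxygen ends up on C8 para to C11. The step also needs both silyl groups to survive the acid, which the bulky enol silyl group and the low temperature should secure.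

Step 4
Reactants: 6 (1S,2R,6R)-2-[(tert-butyldimethylsilyloxy)methyl]-1,6-dimethyl-4-(triisopropylsilyloxy)cyclohex-3-ene-1-carbaldehyde
Product: 7 tert-butyl{[(1R,5R,6S)-6-ethenyl-5,6-dimethyl-3-(triisopropylsilyloxy)cyclohex-2-en-1-yl]methoxy}dimethylsilane
Conditions: Ph3PCH3Br, KN(SiMe3)2, THF, 0 °C to rt
Reagents that add atoms: methyltriphenylphosphonium bromide, C[P+](c1ccccc1)(c1ccccc1)c1ccccc1.[Br-]
Why: Wittig methylenation of a non-enolisable neopentyl aldehyde; the ylide leaves the silyl enol ether and silyl ether alone, and the quaternary C11 cannot epimerise.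

Step 5
Reactants: 7 tert-butyl{[(1R,5R,6S)-6-ethenyl-5,6-dimethyl-3-(triisopropylsilyloxy)cyclohex-2-en-1-yl]methoxy}dimethylsilane
Product: 8 (4S,5R)-3-[(tert-butyldimethylsilyloxy)methyl]-4-ethenyl-4,5-dimethylcyclohex-2-en-1-one
Conditions: Pd(OAc)2 (1.2 equiv), MeCN, 40 °C
Reagents that add atoms: none
Why: Saegusa–Ito oxidation: palladation of the enol ether at C15 and β-hydride elimination of the C14 hydrogen place the alkene at C14=C15, as fixed by the position of the enol ether. The C14 stereocentre is removed, so both C14 epimers of 6 converge.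

Step 6
Reactants: 8 (4S,5R)-3-[(tert-butyldimethylsilyloxy)methyl]-4-ethenyl-4,5-dimethylcyclohex-2-en-1-one
Product: 9 (4S,5R)-3-[(tert-butyldimethylsilyloxy)methyl]-4-ethenyl-2-iodo-4,5-dimethylcyclohex-2-en-1-one
Conditions: I2, pyridine, DMAP (cat.), CH2Cl2, 0 °C to rt
Reagents that add atoms: iodine, II
Why: Amine-mediated α-iodination of a cyclic enone (conjugate addition of the amine, iodination of the enolate, elimination); the isolated vinyl group does not react with iodine under these conditions.

Step 7
Reactants: 9 (4S,5R)-3-[(tert-butyldimethylsilyloxy)methyl]-4-ethenyl-2-iodo-4,5-dimethylcyclohex-2-en-1-one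
Product: 10 (1R,4S,5R)-3-[(tert-butyldimethylsilyloxy)methyl]-4-ethenyl-2-iodo-4,5-dimethylcyclohex-2-en-1-ol
Conditions: (S)-1-methyl-3,3-diphenyltetrahydro-1H,3H-pyrrolo[1,2-c][1,3,2]oxazaborole (0.5 equiv), catecholborane, toluene, −78 to −40 °C; then MeOH
Reagents that add atoms: none
Why: Corey–Bakshi–Shibata reduction, for which 2-haloenones are among the best substrates; the iodoalkene arm acts as the large group, so the (S)-catalyst should deliver hydride to give the (8R) carbinol, with the oxygen trans to both methyls. Catecholborane at low temperature does not hydroborate the vinyl group.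

Step 8
Reactants: 10 (1R,4S,5R)-3-[(tert-butyldimethylsilyloxy)methyl]-4-ethenyl-2-iodo-4,5-dimethylcyclohex-2-en-1-ol
Product: 11 (1R,4S,5R)-4-ethenyl-3-(hydroxymethyl)-2-iodo-4,5-dimethylcyclohex-2-en-1-ol
Conditions: HF·pyridine, pyridine, THF, 0 °C to rt
Reagents that add atoms: none
Why: Fluoride cleavage of a primary silyl ether; buffered HF leaves the allylic alcohol and the vinyl iodide intact.

Step 9
Reactants: 11 (1R,4S,5R)-4-ethenyl-3-(hydroxymethyl)-2-iodo-4,5-dimethylcyclohex-2-en-1-ol
Product: 12 (4S,5R,7R)-4-ethenyl-7-hydroxy-4,5-dimethyl-4,5,6,7-tetrahydro-2-benzofuran-1(3H)-one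
Conditions: Pd(PPh3)4 (10 mol%), CO (1 atm), Et3N, DMF, 60 °C
Reagents that add atoms: carbon monoxide, [C-]#[O+]
Why: Palladium-catalysed carbonylative lactonisation of a (Z)-γ-hydroxy vinyl iodide: oxidative addition to zerovalent palladium, CO insertion, and capture of the acylpalladium by the cis C18 hydroxyl to close the five-membered lactone. The C8 hydroxyl could only form a four-membered ring and stays free.

Step 10
Reactants: 13 [(2S)-2-methyloxiran-2-yl]methanol ((S)-2-methylglycidol); 14 vinylmagnesium bromide
Product: 15 (2R)-2-methylpent-4-ene-1,2-diol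
Conditions: CuI (10 mol%), THF, −30 to 0 °C; aq. NH4Cl
Reagents that add atoms: none
Why: Copper-catalysed Grignard opening of a 2,2-disubstituted epoxide at its unsubstituted carbon, after the first equivalent has deprotonated the hydroxyl. No bond to the stereocentre is broken, and the degenerate Payne shift of this alkoxide returns the same enantiomer.

Step 11
Reactants: 15 (2R)-2-methylpent-4-ene-1,2-diol
Product: 16 (4R)-2,2,4-trimethyl-4-(prop-2-en-1-yl)-1,3-dioxolane
Conditions: 2,2-dimethoxypropane, PPTS (cat.), CH2Cl2, rt
Reagents that add atoms: 2,2-dimethoxypropane, COC(C)(C)OC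
Why: Acid-catalysed transacetalisation of a 1,2-diol; the acetonide masks the tertiary hydroxyl, which would otherwise allow lactol formation, retro-aldol cleavage or cyclisation onto the later ynone.

Step 12
Reactants: 16 (4R)-2,2,4-trimethyl-4-(prop-2-en-1-yl)-1,3-dioxolane
Product: 18 2-[(4R)-2,2,4-trimethyl-1,3-dioxolan-4-yl]acetaldehyde, via ozonide 17 (not isolated)
Conditions: O3, CH2Cl2, −78 °C; then PPh3, −78 °C to rt
Reagents that add atoms: ozone, [O-][O+]=O
Why: Ozonolysis of a terminal alkene with reductive work-up gives the aldehyde that becomes C4.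

Step 13
Reactants: 18 2-[(4R)-2,2,4-trimethyl-1,3-dioxolan-4-yl]acetaldehyde; 19 prop-1-ynylmagnesium bromide
Product: 20 1-[(4R)-2,2,4-trimethyl-1,3-dioxolan-4-yl]pent-3-yn-2-ol (both C2 epimers)
Conditions: THF, −78 to 0 °C
Reagents that add atoms: none
Why: Grignard addition of an alkynyl nucleophile to an aldehyde; no selectivity is needed because the new carbinol is oxidised in the next step.

Step 14
Reactants: 20 1-[(4R)-2,2,4-trimethyl-1,3-dioxolan-4-yl]pent-3-yn-2-ol
Product: 21 1-[(4R)-2,2,4-trimethyl-1,3-dioxolan-4-yl]pent-3-yn-2-one
Conditions: Dess–Martin periodinane, NaHCO3, CH2Cl2, 0 °C to rt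
Reagents that add atoms: none
Why: Dess–Martin oxidation of a propargylic alcohol to the ynone; the buffer protects the acetonide.

Step 15
Reactants: 21 1-[(4R)-2,2,4-trimethyl-1,3-dioxolan-4-yl]pent-3-yn-2-one
Product: 22 (2S)-1-[(4R)-2,2,4-trimethyl-1,3-dioxolan-4-yl]pent-3-yn-2-ol
Conditions: RuCl[(S,S)-TsDPEN](p-cymene) (2 mol%), KOH (2 mol%), i-PrOH, rt
Reagents that add atoms: none
Why: Noyori asymmetric transfer hydrogenation of an α,β-acetylenic ketone; the alkynyl group takes the place of the aryl group in the usual model, so the (S,S)-catalyst should give the (S)-propargylic alcohol (C4) under catalyst control, regardless of the remote C6 centre.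

Step 16
Reactants: 22 (2S)-1-[(4R)-2,2,4-trimethyl-1,3-dioxolan-4-yl]pent-3-yn-2-ol
Product: 24 (2S,3Z)-4-iodo-1-[(4R)-2,2,4-trimethyl-1,3-dioxolan-4-yl]pent-3-en-2-ol, via sodium alkenylalanate 23 (not isolated)
Conditions: NaAlH2(OCH2CH2OMe)2, THF, 0 °C to rt; then I2, THF, −78 °C
Reagents that add atoms: iodine, II
Why: Trans-hydroalumination of a propargylic alcohol: the aluminium alkoxide delivers hydride to the nearer alkyne carbon and aluminium ends on the methyl-bearing carbon in a five-membered ring; iodination with retention gives the (Z)-iodoalkene that carries the C2=C3 geometry.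

Step 17
Reactants: 24 (2S,3Z)-4-iodo-1-[(4R)-2,2,4-trimethyl-1,3-dioxolan-4-yl]pent-3-en-2-ol
Product: 25 tert-butyl({(2S,3Z)-4-iodo-1-[(4R)-2,2,4-trimethyl-1,3-dioxolan-4-yl]pent-3-en-2-yl}oxy)dimethylsilane
Conditions: TBSCl, imidazole, DMF, rt
Reagents that add atoms: tert-butyldimethylsilyl chloride, CC(C)(C)[Si](C)(C)Cl
Why: Standard silylation of a secondary allylic alcohol; this is the only protecting group carried to the end.

Step 18
Reactants: 25 tert-butyl({(2S,3Z)-4-iodo-1-[(4R)-2,2,4-trimethyl-1,3-dioxolan-4-yl]pent-3-en-2-yl}oxy)dimethylsilane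
Product: 26 (2R,4S,5Z)-4-(tert-butyldimethylsilyloxy)-6-iodo-2-methylhept-5-ene-1,2-diol
Conditions: PPTS (cat.), MeOH, rt
Reagents that add atoms: none
Why: Mild acid-catalysed transacetalisation into methanol removes the terminal acetonide; a secondary silyl ether should survive these conditions.

Step 19
Reactants: 26 (2R,4S,5Z)-4-(tert-butyldimethylsilyloxy)-6-iodo-2-methylhept-5-ene-1,2-diol
Product: 28 tert-butyl({(2S,3Z)-4-iodo-1-[(2R)-2-methyloxiran-2-yl]pent-3-en-2-yl}oxy)dimethylsilane, via primary tosylate 27 (not isolated)
Conditions: TsCl, Et3N, Bu2SnO (cat.), CH2Cl2, 0 °C; then K2CO3, MeOH, rt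
Reagents that add atoms: none
Why: Tin-catalysed selective sulfonylation of the primary hydroxyl of a 1,2-diol, then intramolecular Williamson closure by the tertiary alkoxide; the C6–O bond is never broken, so the configuration from 13 is kept.

Step 20
Reactants: 12 (4S,5R,7R)-4-ethenyl-7-hydroxy-4,5-dimethyl-4,5,6,7-tetrahydro-2-benzofuran-1(3H)-one; 28 tert-butyl({(2S,3Z)-4-iodo-1-[(2R)-2-methyloxiran-2-yl]pent-3-en-2-yl}oxy)dimethylsilane
Product: 29 (4S,5R,7R)-7-{[(2S,4S,5Z)-4-(tert-butyldimethylsilyloxy)-1-hydroxy-6-iodo-2-methylhept-5-en-2-yl]oxy}-4-ethenyl-4,5-dimethyl-4,5,6,7-tetrahydro-2-benzofuran-1(3H)-one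
Conditions: BF3·OEt2 (10 mol%), CH2Cl2, −40 °C; 12 in two-fold excess at high concentration, 28 added slowly
Reagents that add atoms: none
Why: Lewis-acid-catalysed alcoholysis of a 2,2-disubstituted epoxide at its more substituted carbon; the alcohol attacks anti to the departing oxygen in a borderline SN2 process, so the (R)-epoxide should give the (6S) tertiary ether and the epoxide oxygen becomes the C19 hydroxyl. The excess of 12 and slow addition of 28 are meant to let capture outrun Meinwald rearrangement and further alkylation of the product; unreacted 12 can be recovered.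

Step 21
Reactants: 29 (4S,5R,7R)-7-{[(2S,4S,5Z)-4-(tert-butyldimethylsilyloxy)-1-hydroxy-6-iodo-2-methylhept-5-en-2-yl]oxy}-4-ethenyl-4,5-dimethyl-4,5,6,7-tetrahydro-2-benzofuran-1(3H)-one
Product: 31 4-O-(tert-butyldimethylsilyl) derivative of the target, via alkylborane 30 (not isolated)
Conditions: 9-BBN (4 equiv), THF, rt to 40 °C; then slow addition to Pd(dppf)Cl2 (20 mol%), AsPh3, Cs2CO3, DMF/THF/H2O, 50 °C, 2 mM
Reagents that add atoms: none
Why: B-alkyl Suzuki–Miyaura macrocyclisation: 9-borabicyclo[3.3.1]nonane adds anti-Markovnikov to the only monosubstituted alkene (the free hydroxyl is taken up as a borinate and released by the aqueous base), and coupling with the vinyl iodide forms C13–C2 with retention of the Z geometry. Closures of this type onto a six-membered ring to give bridged twelve-membered carbocycles are known.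

Step 22
Reactants: 31 4-O-(tert-butyldimethylsilyl) derivative of the target
Product: 32 target
Conditions: HF·pyridine, pyridine, THF, 0 °C to rt
Reagents that add atoms: none
Why: Desilylation under buffered acidic fluoride; basic fluoride is avoided because of the γ-alkoxybutenolide.

## Compound list

1 | (tert-butyldimethylsilyloxy)acetaldehyde | O=CCO[Si](C)(C)C(C)(C)C | starting material
2 | 1-(triphenylphosphoranylidene)propan-2-one | CC(=O)C=P(c1ccccc1)(c1ccccc1)c1ccccc1 | starting material
3 | (E)-5-(tert-butyldimethylsilyloxy)pent-3-en-2-one | CC(=O)/C=C/CO[Si](C)(C)C(C)(C)C | intermediate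
4 | (E)-5-(tert-butyldimethylsilyloxy)-2-(triisopropylsilyloxy)penta-1,3-diene | C=C(O[Si](C(C)C)(C(C)C)C(C)C)/C=C/CO[Si](C)(C)C(C)(C)C | intermediate
5 | (E)-2-methylbut-2-enal (tiglic aldehyde) | C/C=C(\C)C=O | starting material
6 | (1S,2R,6R)-2-[(tert-butyldimethylsilyloxy)methyl]-1,6-dimethyl-4-(triisopropylsilyloxy)cyclohex-3-ene-1-carbaldehyde | C[C@@H]1CC(O[Si](C(C)C)(C(C)C)C(C)C)=C[C@@H](CO[Si](C)(C)C(C)(C)C)[C@@]1(C)C=O | intermediate
7 | tert-butyl{[(1R,5R,6S)-6-ethenyl-5,6-dimethyl-3-(triisopropylsilyloxy)cyclohex-2-en-1-yl]methoxy}dimethylsilane | C[C@@H]1CC(O[Si](C(C)C)(C(C)C)C(C)C)=C[C@@H](CO[Si](C)(C)C(C)(C)C)[C@@]1(C)C=C | intermediate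
8 | (4S,5R)-3-[(tert-butyldimethylsilyloxy)methyl]-4-ethenyl-4,5-dimethylcyclohex-2-en-1-one | C[C@@H]1CC(=O)C=C(CO[Si](C)(C)C(C)(C)C)[C@@]1(C)C=C | intermediate
9 | (4S,5R)-3-[(tert-butyldimethylsilyloxy)methyl]-4-ethenyl-2-iodo-4,5-dimethylcyclohex-2-en-1-one | C[C@@H]1CC(=O)C(I)=C(CO[Si](C)(C)C(C)(C)C)[C@@]1(C)C=C | intermediate
10 | (1R,4S,5R)-3-[(tert-butyldimethylsilyloxy)methyl]-4-ethenyl-2-iodo-4,5-dimethylcyclohex-2-en-1-ol | C[C@@H]1C[C@@H](O)C(I)=C(CO[Si](C)(C)C(C)(C)C)[C@@]1(C)C=C | intermediate
11 | (1R,4S,5R)-4-ethenyl-3-(hydroxymethyl)-2-iodo-4,5-dimethylcyclohex-2-en-1-ol | C[C@@H]1C[C@@H](O)C(I)=C(CO)[C@@]1(C)C=C | intermediate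
12 | (4S,5R,7R)-4-ethenyl-7-hydroxy-4,5-dimethyl-4,5,6,7-tetrahydro-2-benzofuran-1(3H)-one | C[C@@H]1C[C@@H](O)C2=C(COC2=O)[C@@]1(C)C=C | intermediate
13 | [(2S)-2-methyloxiran-2-yl]methanol ((S)-2-methylglycidol) | C[C@]1(CO)CO1 | starting material
14 | vinylmagnesium bromide | C=C[Mg]Br | starting material
15 | (2R)-2-methylpent-4-ene-1,2-diol | C=CC[C@@](C)(O)CO | intermediate
16 | (4R)-2,2,4-trimethyl-4-(prop-2-en-1-yl)-1,3-dioxolane | C=CC[C@]1(C)COC(C)(C)O1 | intermediate
17 | 3-{[(4R)-2,2,4-trimethyl-1,3-dioxolan-4-yl]methyl}-1,2,4-trioxolane (ozonide, epimers at the trioxolane carbon) | O1OCOC1C[C@]2(C)COC(C)(C)O2 | intermediate (not isolated)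
18 | 2-[(4R)-2,2,4-trimethyl-1,3-dioxolan-4-yl]acetaldehyde | O=CC[C@]1(C)COC(C)(C)O1 | intermediate
19 | prop-1-ynylmagnesium bromide | CC#C[Mg]Br | starting material
20 | 1-[(4R)-2,2,4-trimethyl-1,3-dioxolan-4-yl]pent-3-yn-2-ol (both C2 epimers) | CC#CC(O)C[C@]1(C)COC(C)(C)O1 | intermediate
21 | 1-[(4R)-2,2,4-trimethyl-1,3-dioxolan-4-yl]pent-3-yn-2-one | CC#CC(=O)C[C@]1(C)COC(C)(C)O1 | intermediate
22 | (2S)-1-[(4R)-2,2,4-trimethyl-1,3-dioxolan-4-yl]pent-3-yn-2-ol | CC#C[C@@H](O)C[C@]1(C)COC(C)(C)O1 | intermediate
23 | sodium cyclic alkenyl(alkoxy)bis(2-methoxyethoxy)aluminate of 22 (aluminium on C2, oxygen of C4) | CC1=C[C@H](C[C@]2(C)COC(C)(C)O2)O[Al-]1(OCCOC)OCCOC.[Na+] | intermediate (not isolated)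
24 | (2S,3Z)-4-iodo-1-[(4R)-2,2,4-trimethyl-1,3-dioxolan-4-yl]pent-3-en-2-ol | C/C(I)=C/[C@@H](O)C[C@]1(C)COC(C)(C)O1 | intermediate
25 | tert-butyl({(2S,3Z)-4-iodo-1-[(4R)-2,2,4-trimethyl-1,3-dioxolan-4-yl]pent-3-en-2-yl}oxy)dimethylsilane | C/C(I)=C/[C@@H](O[Si](C)(C)C(C)(C)C)C[C@]1(C)COC(C)(C)O1 | intermediate
26 | (2R,4S,5Z)-4-(tert-butyldimethylsilyloxy)-6-iodo-2-methylhept-5-ene-1,2-diol | C/C(I)=C/[C@@H](O[Si](C)(C)C(C)(C)C)C[C@@](C)(O)CO | intermediate
27 | (2R,4S,5Z)-4-(tert-butyldimethylsilyloxy)-2-hydroxy-6-iodo-2-methylhept-5-en-1-yl 4-methylbenzenesulfonate | C/C(I)=C/[C@@H](O[Si](C)(C)C(C)(C)C)C[C@@](C)(O)COS(=O)(=O)c1ccc(C)cc1 | intermediate (not isolated)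
28 | tert-butyl({(2S,3Z)-4-iodo-1-[(2R)-2-methyloxiran-2-yl]pent-3-en-2-yl}oxy)dimethylsilane | C/C(I)=C/[C@@H](O[Si](C)(C)C(C)(C)C)C[C@]1(C)CO1 | intermediate
29 | (4S,5R,7R)-7-{[(2S,4S,5Z)-4-(tert-butyldimethylsilyloxy)-1-hydroxy-6-iodo-2-methylhept-5-en-2-yl]oxy}-4-ethenyl-4,5-dimethyl-4,5,6,7-tetrahydro-2-benzofuran-1(3H)-one | C/C(I)=C/[C@@H](O[Si](C)(C)C(C)(C)C)C[C@@](C)(CO)O[C@@H]1C[C@@H](C)[C@](C)(C=C)C2=C1C(=O)OC2 | intermediate
30 | C13 alkylborane of 29 (9-borabicyclo[3.3.1]nonan-9-yl on C13, C19 oxygen as its borinate) | C/C(I)=C/[C@@H](O[Si](C)(C)C(C)(C)C)C[C@@](C)(COB3C4CCCC3CCC4)O[C@@H]1C[C@@H](C)[C@](C)(CCB3C4CCCC3CCC4)C2=C1C(=O)OC2 | intermediate (not isolated)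
31 | 4-O-(tert-butyldimethylsilyl) derivative of the target | C/C1=C/[C@@H](O[Si](C)(C)C(C)(C)C)C[C@@](C)(CO)O[C@@H]2C[C@@H](C)[C@](C)(CC1)C1=C2C(=O)OC1 | intermediate
32 | target | C/C1=C/[C@@H](O)C[C@@](C)(CO)O[C@@H]2C[C@@H](C)[C@](C)(CC1)C1=C2C(=O)OC1 | target

## Step count and risk

Total step count: 22. Longest linear sequence: 13 steps (steps 10–19, then 20–22); the other branch is 12 steps (steps 1–9, then 20–22).

**Step 20 (ether formation).** The hindered secondary hydroxyl may capture the activated epoxide too slowly, so that Meinwald rearrangement or oligomerisation of the epoxide wins. The liberated primary hydroxyl may be alkylated a second time. Ionisation to a free tertiary cation would erode the inversion at C6.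
Fallback, from 12 and 28, back at 31: the two partners are tethered first, which removes the stoichiometry and over-alkylation problems. Alcohol 12 is hydroborated with 9-BBN to the C13 alkylborane carrying the C8 oxygen as its borinate F1. This is cross-coupled with 28 (Pd(dppf)Cl2, AsPh3, Cs2CO3) to give the seco epoxy alcohol F2. The ether is then closed within the molecule by acid-catalysed epoxide opening at high dilution, which gives 31 directly and replaces steps 20 and 21. The closure itself is less precedented than step 20, so this remains the second choice.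

**Step 21 (macrocyclisation).** Hydroboration of the neopentyl vinyl group may be slow, and the palladium intermediate may be intercepted between molecules (oligomerisation) or lose iodine by protodehalogenation before the strained ring closes.
Fallback, from 29, back at 31: the ring is closed by olefin metathesis instead. Stille coupling of 29 with tributyl(vinyl)stannane (Pd(PPh3)4, CuI) gives the (Z)-diene F3. Ring-closing metathesis with the second-generation Grubbs catalyst RuCl2(=CHPh)(H2IMes)(PCy3) forms C12=C13 and gives the macrocyclic diene F4. Diimide (from 2-nitrobenzenesulfonyl hydrazide and Et3N) saturates the disubstituted C12=C13 alkene in preference to the trisubstituted and tetrasubstituted ones, giving 31.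

**Step 3 (key step).** The trisubstituted enal is a slow dienophile. The diene may be desilylated or oligomerised by the acid before it adds, and a background pathway not controlled by the catalyst would lower the enantiofacial discrimination.
Fallback, from 4 and 5, back at 10: the same cycloaddition is run with an achiral Lewis acid (Me2AlCl), and the racemate is resolved by the reagent-controlled reduction. The cycloaddition gives 6 together with its mirror image, ent-adduct F5. Steps 4–6 carry the pair on to 7 with ent-enol ether F6, 8 with ent-enone F7 and 9 with ent-iodoenone F8. The (S)-oxazaborolidine reduction of step 7 then gives the (8R) carbinol from both, that is 10 and the diastereomeric iodoenol F9, which are separated by chromatography. Half of the material is lost, and the outcome depends on step 7 being reagent-controlled.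

**Step 7 (C8 carbinol).** The ring is expected to prefer hydride delivery to the other face of the ketone; if this preference is strong, the catalyst may not override it and facial selectivity will be poor.
Fallback, from 9, back at 10: the substrate preference is accepted and the carbinol is inverted. Luche reduction (NaBH4, CeCl3·7H2O, MeOH) should give the (8S) cis-iodoenol F10. Mitsunobu reaction with 4-nitrobenzoic acid (PPh3, diisopropyl azodicarboxylate) inverts C8 to the (8R) 4-nitrobenzoate F11, and K2CO3 in MeOH releases 10.

## Further compounds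

F1 | step 20 | C13 alkylborane of 12 with the C8 oxygen as 9-borabicyclo[3.3.1]nonane borinate | C[C@@H]1C[C@@H](OB3C4CCCC3CCC4)C2=C(COC2=O)[C@@]1(C)CCB3C4CCCC3CCC4
F2 | step 20 | seco epoxy alcohol (C13–C2 joined, C8 hydroxyl free, (R)-epoxide at C6/C19, C4 O-TBS) | C/C(=C/[C@@H](O[Si](C)(C)C(C)(C)C)C[C@]1(C)CO1)CC[C@@]2(C)[C@H](C)C[C@@H](O)C3=C2COC3=O
F3 | step 21 | (Z)-diene from 29 (vinyl in place of iodine on C2) | C/C(C=C)=C/[C@@H](O[Si](C)(C)C(C)(C)C)C[C@@](C)(CO)O[C@@H]1C[C@@H](C)[C@](C)(C=C)C2=C1C(=O)OC2
F4 | step 21 | 12,13-didehydro-4-O-(tert-butyldimethylsilyl) derivative of the target (geometry of C12=C13 open) | C/C1=C/[C@@H](O[Si](C)(C)C(C)(C)C)C[C@@](C)(CO)O[C@@H]2C[C@@H](C)[C@](C)(C=C1)C1=C2C(=O)OC1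
F5 | step 3 | (1R,2S,6S)-2-[(tert-butyldimethylsilyloxy)methyl]-1,6-dimethyl-4-(triisopropylsilyloxy)cyclohex-3-ene-1-carbaldehyde (enantiomer of 6) | C[C@H]1CC(O[Si](C(C)C)(C(C)C)C(C)C)=C[C@H](CO[Si](C)(C)C(C)(C)C)[C@]1(C)C=O
F6 | step 3 | tert-butyl{[(1S,5S,6R)-6-ethenyl-5,6-dimethyl-3-(triisopropylsilyloxy)cyclohex-2-en-1-yl]methoxy}dimethylsilane (enantiomer of 7) | C[C@H]1CC(O[Si](C(C)C)(C(C)C)C(C)C)=C[C@H](CO[Si](C)(C)C(C)(C)C)[C@]1(C)C=C
F7 | step 3 | (4R,5S)-3-[(tert-butyldimethylsilyloxy)methyl]-4-ethenyl-4,5-dimethylcyclohex-2-en-1-one (enantiomer of 8) | C[C@H]1CC(=O)C=C(CO[Si](C)(C)C(C)(C)C)[C@]1(C)C=C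
F8 | step 3 | (4R,5S)-3-[(tert-butyldimethylsilyloxy)methyl]-4-ethenyl-2-iodo-4,5-dimethylcyclohex-2-en-1-one (enantiomer of 9) | C[C@H]1CC(=O)C(I)=C(CO[Si](C)(C)C(C)(C)C)[C@]1(C)C=C
F9 | step 3 | (1R,4R,5S)-3-[(tert-butyldimethylsilyloxy)methyl]-4-ethenyl-2-iodo-4,5-dimethylcyclohex-2-en-1-ol | C[C@H]1C[C@@H](O)C(I)=C(CO[Si](C)(C)C(C)(C)C)[C@]1(C)C=C
F10 | step 7 | (1S,4S,5R)-3-[(tert-butyldimethylsilyloxy)methyl]-4-ethenyl-2-iodo-4,5-dimethylcyclohex-2-en-1-ol | C[C@@H]1C[C@H](O)C(I)=C(CO[Si](C)(C)C(C)(C)C)[C@@]1(C)C=C
F11 | step 7 | (1R,4S,5R)-3-[(tert-butyldimethylsilyloxy)methyl]-4-ethenyl-2-iodo-4,5-dimethylcyclohex-2-en-1-yl 4-nitrobenzoate | C[C@@H]1C[C@@H](OC(=O)c2ccc(cc2)[N+](=O)[O-])C(I)=C(CO[Si](C)(C)C(C)(C)C)[C@@]1(C)C=C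
A1 | alternative 1 | twelve-membered ether carbocycle with C6 carboxylic acid, (E)-C3=C4 alkene, C2 trimethylsilyloxy group, triisopropylsilyloxymethyl on C14 and 4-methoxybenzyloxymethyl on C15 | C[C@@]1(O[Si](C)(C)C)/C=C/C[C@@](C)(C(=O)O)O[C@@H]2C[C@@H](C)[C@](C)(CC1)C(CO[Si](C(C)C)(C(C)C)C(C)C)=C2COCc3ccc(OC)cc3
A2 | alternative 2 | bridged bicyclic β-keto ester (enol form) with the tertiary ether, free C19 hydroxyl and C4 O-TBS | C/C1=C/[C@@H](O[Si](C)(C)C(C)(C)C)C[C@@](C)(CO)O[C@@H]2C[C@@H](C)[C@](C)(CC1)C(O)=C2C(=O)OC
A3 | alternative 3 | 2-allyl-2,3-dimethyl-5-(tert-butyldimethylsilyloxy)cyclohexanone with C8, C10 and C11 as in the target | C=CC[C@@]1(C)[C@H](C)C[C@@H](O[Si](C)(C)C(C)(C)C)CC1=O
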